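Eudesmane numbering: ring A = C1–C5, C10; ring B = C5–C10; acrylate = C11–C13. The route rests on disconnecting C6–C7 of ring B. It exploits two features. C7 is the allylic carbon of the C11=C13 acrylate, and C6 sits beta to C4 of ring A, which can be a ketone until C15 is attached. An intramolecular Hosomi–Sakurai addition of a 2-(methoxycarbonyl)allylsilane (attack through C7) to an alpha-methylene ketone (acceptor C6) closes ring B, sets C7 and C5, and unveils the acrylate in one operation. The precursor is a monocyclic enone whose only stereocentre, C10, stems from a catalytic asymmetric conjugate addition. Its E/Z mixture converges.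

Key step: step 6

Assumption: the antipode of the leucinol-derived NHC ligand that gives the (R)-configured C10 is fixed by a test run on 1; both antipodes are accessible from commercial (S)- and (R)-leucinol.

Step 1
Reactants: 1 3-methylcyclohex-2-en-1-one; 2 but-3-en-1-ylmagnesium bromide; 3 dimethyl(methylidene)ammonium iodide
Product: 5 (3R)-3-(but-3-en-1-yl)-2-[(dimethylamino)methyl]-3-methylcyclohexan-1-one (C5 epimers), via bromomagnesium enolate 4 (not isolated)
Conditions: Cu(OTf)2 (3 mol %), 1-(1-hydroxy-4-methylpentan-2-yl)-3-mesitylimidazolinium hexafluorophosphate (single antipode, 4 mol %), Et2O, −30 °C; then 3, THF, −30 °C to rt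
Reagents that add atoms: none
Why: Copper-catalysed asymmetric conjugate addition of a Grignard reagent to a beta-substituted cyclic enone sets the quaternary C10 under ligand control, and the regiodefined enolate 4 is captured at C5 by the small, very electrophilic iminium salt (Mannich reaction), the C5 configuration being irrelevant because C5 becomes sp2 in step 5.

Step 2
Reactants: 5 Mannich base
Product: 8 3-[(1R)-2-[(dimethylamino)methyl]-1-methyl-3-oxocyclohexyl]propanal (C5 epimers), via trifluoroacetate salt 6 (not isolated), via ozonide 7 (not isolated)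
Conditions: CF3CO2H (1.1 equiv), CH2Cl2, −78 °C; O3; Me2S, −78 °C to rt; aq NaHCO3
Reagents that add atoms: ozone, [O-][O+]=O; trifluoroacetic acid, OC(=O)C(F)(F)F (counter-ion in 6 and 7 only)
Why: Ozonolysis with reductive work-up cleaves the only C=C bond of 5 to the C7 aldehyde, the amine being shielded from ozone as its ammonium salt 6.

Step 3
Reactants: 9 trimethyl phosphonoacetate; 10 (iodomethyl)trimethylsilane
Product: 12 methyl 2-(dimethoxyphosphoryl)-3-(trimethylsilyl)propanoate (racemic), via sodium phosphonoacetate 11 (not isolated)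
Conditions: NaH, DMSO–THF, 0 °C; then 10, 60 °C
Reagents that add atoms: sodium hydride, [Na+].[H-] (sodium in 11 only)
Why: SN2 alkylation of the stabilised phosphonoacetate anion 11 by the primary iodide gives the alpha-branched Horner–Wadsworth–Emmons reagent, whose stereocentre is lost in step 4.

Step 4
Reactants: 8 amino keto aldehyde; 12 silyl phosphonate
Product: 14 methyl 5-[(1R)-2-[(dimethylamino)methyl]-1-methyl-3-oxocyclohexyl]-2-[(trimethylsilyl)methyl]pent-2-enoate (E/Z mixture; C5 epimers), via sodium phosphonate anion 13 (not isolated)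
Conditions: NaH, THF, 0 °C; then 8, −78 to 0 °C
Reagents that add atoms: sodium hydride, [Na+].[H-] (sodium in 13 only)
Why: Horner–Wadsworth–Emmons olefination occurs only at the aldehyde because the hindered ketone does not react with the alpha-branched phosphonate anion, and the alkene geometry need not be controlled since both isomers converge in step 6.

Step 5
Reactants: 14 allylsilane Mannich base
Product: 16 methyl 5-[(1R)-1-methyl-2-methylidene-3-oxocyclohexyl]-2-[(trimethylsilyl)methyl]pent-2-enoate (E/Z mixture), via methiodide 15 (not isolated)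
Conditions: MeI, Et2O, rt, evaporate; then aq NaHCO3, CH2Cl2, rt; used at once
Reagents that add atoms: iodomethane, CI (methyl group and iodide in 15 only)
Why: Exhaustive methylation turns the amine into a leaving group and mild base triggers E1cB elimination (the classical Mannich-base route to alpha-methylene ketones), which also erases the C5 epimer mixture.

Step 6
Reactants: 16 alpha-methylene ketone allylsilane
Product: 18 methyl 2-[(2R,4aR,8aR)-4a-methyl-8-oxodecahydronaphthalen-2-yl]prop-2-enoate (trans-decalone; 5-alpha-H; equatorial C7 acrylate), via trichlorotitanium enolate 17 (not isolated)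
Conditions: TiCl4 (2.2 equiv), CH2Cl2 (high dilution), −78 to −30 °C; H2O; then DBU (0.2 equiv), toluene, 60 °C
Reagents that add atoms: titanium tetrachloride, Cl[Ti](Cl)(Cl)Cl (TiCl3 unit in 17 only)
Why: TiCl4 binds the C4 ketone of the s-cis-locked enone and makes the exocyclic terminus C6 strongly electrophilic; the allylsilane attacks through its gamma carbon C7 (SE2'), the C13–Si bond collapses into the C11=C13 double bond with loss of Me3SiCl, and the trichlorotitanium enolate 17 is left, which is the intramolecular Hosomi–Sakurai conjugate allylation known for 2-(alkoxycarbonyl)allylsilanes. Ring B closes as a six-membered ring, endo-trig at the acceptor C5=C6 and exo-trig at the donor C7=C11. C7 is controlled by C10: since C4, C5, C6 and C10 must stay coplanar in the activated enone, the C10 methyl group is forced axial on the nascent ring B chair, only one chair is open, and the bulky C11 arm takes the equatorial site, which gives (7R). C5 is planar in 16 and in 17 and is set under thermodynamic control: it stays alpha to the ketone after protonation, so DBU funnels both C5 epimers into the trans-decalone that keeps the side chain equatorial. The step needs 1,4- over 1,2-addition, secured by the unhindered CH2 terminus and by the bridged bicyclo[3.3.1]nonane that 1,2-attack would have to build, and gamma- over alpha-attack, secured by the beta-silicon effect. Both alkene isomers of 16 lose their geometry when C11 becomes the acrylate carbon and should converge on the same product.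

Step 7
Reactants: 18 decalone acrylate
Product: 20 methyl 2-[(2R,4aS,8aR)-4a-methyl-8-(trifluoromethylsulfonyloxy)-1,2,3,4,4a,5,6,8a-octahydronaphthalen-2-yl]prop-2-enoate (same spatial arrangement; the C10 descriptor changes by priority only), via potassium enolate 19 (not isolated)
Conditions: KN(SiMe3)2 (1.05 equiv), THF, −78 °C; then N-(5-chloropyridin-2-yl)-1,1,1-trifluoro-N-(trifluoromethylsulfonyl)methanesulfonamide, −78 °C
Reagents that add atoms: N-(5-chloropyridin-2-yl)-1,1,1-trifluoro-N-(trifluoromethylsulfonyl)methanesulfonamide, FC(F)(F)S(=O)(=O)N(c1ccc(Cl)cn1)S(=O)(=O)C(F)(F)F; potassium bis(trimethylsilyl)amide, [K+].C[Si](C)(C)[N-][Si](C)(C)C (potassium in 19 only)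
Why: Kinetic deprotonation by the bulky, non-nucleophilic amide takes the accessible C3–H rather than the tertiary C5–H, and O-sulfonylation (enol triflate formation) fixes the C3=C4 double bond and thereby locks C5.

Step 8
Reactants: 20 enol triflate; 21 (tributylstannyl)methanol
Product: 22 methyl 2-[(2R,4aR,8aR)-8-(hydroxymethyl)-4a-methyl-1,2,3,4,4a,5,6,8a-octahydronaphthalen-2-yl]prop-2-enoate
Conditions: Pd(PPh3)4 (5 mol %), LiCl (3 equiv), 1,4-dioxane, 90 °C
Reagents that add atoms: none
Why: Stille cross-coupling, in which zerovalent palladium inserts into the alkenyl C4–O triflate bond, LiCl eases transmetalation and the hydroxymethyl group is transferred in preference to butyl, installs C15 with retention of the C3=C4 position and of all stereocentres.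

Step 9
Reactants: 22 allylic alcohol; 23 (E)-4-hydroxycinnamic acid (p-coumaric acid)
Product: 24 methyl 2-[(2R,4aR,8aR)-8-({[(2E)-3-(4-hydroxyphenyl)prop-2-enoyl]oxy}methyl)-4a-methyl-1,2,3,4,4a,5,6,8a-octahydronaphthalen-2-yl]prop-2-enoate (target)
Conditions: PPh3, DIAD, THF, 0 °C to rt
Reagents that add atoms: none
Why: Mitsunobu esterification engages only the carboxylic acid of 23, which is several pKa units more acidic than its phenol, and displaces the activated primary allylic oxygen at C15 by SN2 without touching any stereocentre or the E-alkene.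

Compound list
1 | 3-methylcyclohex-2-en-1-one | CC1=CC(=O)CCC1 | starting material
2 | but-3-en-1-ylmagnesium bromide | C=CCC[Mg]Br | starting material
3 | dimethyl(methylidene)ammonium iodide | C=[N+](C)C.[I-] | starting material
4 | bromomagnesium (3R)-3-(but-3-en-1-yl)-3-methylcyclohex-1-en-1-olate | C=CCC[C@@]1(C)CCCC(O[Mg]Br)=C1 | intermediate
5 | (3R)-3-(but-3-en-1-yl)-2-[(dimethylamino)methyl]-3-methylcyclohexan-1-one, C5 epimers | C=CCC[C@@]1(C)CCCC(=O)C1CN(C)C | intermediate
6 | trifluoroacetate salt of 5 | C=CCC[C@@]1(C)CCCC(=O)C1C[NH+](C)C.[O-]C(=O)C(F)(F)F | intermediate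
7 | 1,2,4-trioxolane (ozonide) of 6 | C1OOC(O1)CC[C@@]2(C)CCCC(=O)C2C[NH+](C)C.[O-]C(=O)C(F)(F)F | intermediate
8 | 3-[(1R)-2-[(dimethylamino)methyl]-1-methyl-3-oxocyclohexyl]propanal, C5 epimers | O=CCC[C@@]1(C)CCCC(=O)C1CN(C)C | intermediate
9 | trimethyl phosphonoacetate | COC(=O)CP(=O)(OC)OC | starting material
10 | (iodomethyl)trimethylsilane | C[Si](C)(C)CI | starting material
11 | sodium salt of 9 | COC(=O)[CH-]P(=O)(OC)OC.[Na+] | intermediate
12 | methyl 2-(dimethoxyphosphoryl)-3-(trimethylsilyl)propanoate, racemic | COC(=O)C(C[Si](C)(C)C)P(=O)(OC)OC | intermediate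
13 | sodium salt of 12 | COC(=O)[C-](C[Si](C)(C)C)P(=O)(OC)OC.[Na+] | intermediate
14 | methyl 5-[(1R)-2-[(dimethylamino)methyl]-1-methyl-3-oxocyclohexyl]-2-[(trimethylsilyl)methyl]pent-2-enoate, E/Z mixture, C5 epimers | COC(=O)C(C[Si](C)(C)C)=CCC[C@@]1(C)CCCC(=O)C1CN(C)C | intermediate
15 | methiodide of 14 | COC(=O)C(C[Si](C)(C)C)=CCC[C@@]1(C)CCCC(=O)C1C[N+](C)(C)C.[I-] | intermediate
16 | methyl 5-[(1R)-1-methyl-2-methylidene-3-oxocyclohexyl]-2-[(trimethylsilyl)methyl]pent-2-enoate, E/Z mixture | COC(=O)C(C[Si](C)(C)C)=CCC[C@@]1(C)CCCC(=O)C1=C | intermediate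
17 | trichlorotitanium C4=C5 enolate of 18 | C=C(C(=O)OC)[C@@H]1CC[C@@]2(C)CCCC(O[Ti](Cl)(Cl)Cl)=C2C1 | intermediate
18 | methyl 2-[(2R,4aR,8aR)-4a-methyl-8-oxodecahydronaphthalen-2-yl]prop-2-enoate | C=C(C(=O)OC)[C@@H]1CC[C@@]2(C)CCCC(=O)[C@@H]2C1 | intermediate
19 | potassium C3=C4 enolate of 18 | C=C(C(=O)OC)[C@@H]1CC[C@@]2(C)CCC=C([O-])[C@@H]2C1.[K+] | intermediate
20 | methyl 2-[(2R,4aS,8aR)-4a-methyl-8-(trifluoromethylsulfonyloxy)-1,2,3,4,4a,5,6,8a-octahydronaphthalen-2-yl]prop-2-enoate | C=C(C(=O)OC)[C@@H]1CC[C@@]2(C)CCC=C(OS(=O)(=O)C(F)(F)F)[C@@H]2C1 | intermediate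
21 | (tributylstannyl)methanol | OC[Sn](CCCC)(CCCC)CCCC | starting material
22 | methyl 2-[(2R,4aR,8aR)-8-(hydroxymethyl)-4a-methyl-1,2,3,4,4a,5,6,8a-octahydronaphthalen-2-yl]prop-2-enoate | C=C(C(=O)OC)[C@@H]1CC[C@@]2(C)CCC=C(CO)[C@@H]2C1 | intermediate
23 | (E)-4-hydroxycinnamic acid | O=C(O)/C=C/c1ccc(O)cc1 | starting material
24 | methyl 2-[(2R,4aR,8aR)-8-({[(2E)-3-(4-hydroxyphenyl)prop-2-enoyl]oxy}methyl)-4a-methyl-1,2,3,4,4a,5,6,8a-octahydronaphthalen-2-yl]prop-2-enoate | C=C(C(=O)OC)[C@@H]1CC[C@@]2(C)CCC=C(COC(=O)/C=C/c3ccc(O)cc3)[C@@H]2C1 | target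

Total step count: 9. Longest linear sequence: 8 (steps 1, 2, 4, 5, 6, 7, 8, 9 from 1); step 3 is a one-step side branch.

Steps most likely to fail

Step 6. The ester on C11 lowers the nucleophilicity of the allylsilane. Protodesilylation or oligomerisation of the activated enone may therefore outrun ring closure.
- The fallback inverts the polarity of the same C6–C7 closure and uses a radical addition–fragmentation. It sets out from 8 and comes back at 18.
- A Morita–Baylis–Hillman reaction of 8 with methyl acrylate (DABCO) should give the allylic alcohol F1.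
- Ac2O/DMAP should give the acetate F2, and SN2' displacement with PhSO2Na the allyl sulfone F3.
- MeI then gives the methiodide F4, and aqueous NaHCO3 the alpha-methylene ketone F5.
- With Bu3SnH/AIBN (benzene, 80 °C, slow addition) a stannyl radical adds to the ketone oxygen. The allylic O-stannyl ketyl radical closes 6-exo-trig from C6 onto C7 through the same chair. The alpha-ester radical then expels the phenylsulfonyl radical.
- The tributyltin enolate F6 is protonated and equilibrated with DBU to 18.

Step 7. The amide base or the potassium enolate may add to the acrylate, so that Michael-type oligomerisation consumes the material before O-sulfonylation.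
- The fallback masks the acrylate. It sets out from 18 and comes back at 20.
- Conjugate addition of PhSH (Et3N cat., CH2Cl2) should give the beta-phenylthio ester F7 (C11 epimers).
- KN(SiMe3)2 gives the potassium enolate F8, and the same triflating reagent gives the enol triflate F9.
- mCPBA (1 equiv, −78 °C) gives the sulfoxide F10.
- Thermal syn-elimination (toluene, 110 °C) restores C11=C13 and delivers 20.

Step 1. The hindered magnesium enolate next to the new quaternary carbon may react sluggishly with the suspended iminium salt, so that proton transfer and loss of the enolate regiochemistry compete.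
- The fallback separates the two events. It sets out from enolate 4 (made from 1 and 2 as in step 1) and comes back at 5.
- A quench with Me3SiCl gives the trimethylsilyl enol ether F11, which is isolated.
- F11 is then treated with 3 in CH2Cl2 under homogeneous conditions (Mukaiyama-type Mannich reaction, basic work-up) to give 5.

Further compounds
F1 | step 6 | methyl 2-{1-hydroxy-3-[(1R)-2-[(dimethylamino)methyl]-1-methyl-3-oxocyclohexyl]propyl}prop-2-enoate | C=C(C(=O)OC)C(O)CC[C@@]1(C)CCCC(=O)C1CN(C)C
F2 | step 6 | acetate of F1 | C=C(C(=O)OC)C(OC(C)=O)CC[C@@]1(C)CCCC(=O)C1CN(C)C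
F3 | step 6 | methyl 5-[(1R)-2-[(dimethylamino)methyl]-1-methyl-3-oxocyclohexyl]-2-[(phenylsulfonyl)methyl]pent-2-enoate | COC(=O)C(CS(=O)(=O)c1ccccc1)=CCC[C@@]2(C)CCCC(=O)C2CN(C)C
F4 | step 6 | methiodide of F3 | COC(=O)C(CS(=O)(=O)c1ccccc1)=CCC[C@@]2(C)CCCC(=O)C2C[N+](C)(C)C.[I-]
F5 | step 6 | methyl 5-[(1R)-1-methyl-2-methylidene-3-oxocyclohexyl]-2-[(phenylsulfonyl)methyl]pent-2-enoate | COC(=O)C(CS(=O)(=O)c1ccccc1)=CCC[C@@]2(C)CCCC(=O)C2=C
F6 | step 6 | tributyltin C4=C5 enolate of 18 | C=C(C(=O)OC)[C@@H]1CC[C@@]2(C)CCCC(O[Sn](CCCC)(CCCC)CCCC)=C2C1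
F7 | step 7 | thiophenol adduct of 18 (methyl 2-(decalonyl)-3-(phenylsulfanyl)propanoate, C11 epimers) | COC(=O)C(CSc1ccccc1)[C@@H]2CC[C@@]3(C)CCCC(=O)[C@@H]3C2
F8 | step 7 | potassium C3=C4 enolate of F7 | COC(=O)C(CSc1ccccc1)[C@@H]2CC[C@@]3(C)CCC=C([O-])[C@@H]3C2.[K+]
F9 | step 7 | C3=C4 enol triflate of F7 | COC(=O)C(CSc1ccccc1)[C@@H]2CC[C@@]3(C)CCC=C(OS(=O)(=O)C(F)(F)F)[C@@H]3C2
F10 | step 7 | sulfoxide of F9 | COC(=O)C(CS(=O)c1ccccc1)[C@@H]2CC[C@@]3(C)CCC=C(OS(=O)(=O)C(F)(F)F)[C@@H]3C2
F11 | step 1 | {[(3R)-3-(but-3-en-1-yl)-3-methylcyclohex-1-en-1-yl]oxy}trimethylsilane | C=CCC[C@@]1(C)CCCC(O[Si](C)(C)C)=C1
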